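**Plan**

- Target numbered as a 12-oxabicyclo[9.1.0]dodec-4-ene: C1 and C11 are the oxirane carbons (C11 bears CH3), C4 bears CO2H, C6 the benzoate, C7 the two methyl groups.
- Enabling feature: C4 is an sp2 carbon whose ring neighbour C3 lies cis to the C6 arm across C4=C5, and C2–C3 is an unsubstituted two-carbon link ending on oxirane carbon C1. The 11-membered ring therefore opens at C3–C4 into a C4–I bond already cis to the chain and a vinyl group on C1 (latent C3–B bond); both helpers leave in the ring closure itself.
- Cuts (retro order): CO2H from a 2-(trimethylsilyl)ethyl ester; ring bond C3–C4; oxirane O12 from the E C1=C11 alkene of a 1,3-diene; benzoate C–O; C4–I/C5–H from a 4-hydroxy-2-ynoate; C5–C6 (propiolate + α-quaternary aldehyde); C1–C2 and C11–CH3 (alkyne carboalumination/vinylation); C7–C8 (enolate alkylation).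
- Forward: the open chain C6–C11/C1–C3 is built first, C4/C5 are added as a propiolate, the oxirane ring is made next and the 11-membered carbocycle is closed last; ester cleavage ends the route.
- Stereochemistry: C6 by ligand-controlled zinc–ProPhenol alkynylation; C4=C5 geometry by alkoxide-directed anti-hydroalumination/iodination and stereoretentive coupling; C1 and C11 together by ent-Shi epoxidation of the E alkene made by syn-carboalumination. The elements are set independently under reagent control, so minor isomers are diastereomers, expected to be removable after ring closure at the latest.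

Key step: step 10

Assumption: (R,R)-ProPhenol is taken to deliver the alkynyl group to the Re face of aldehyde 9, the face it selects in other aldehyde alkynylations; if the sense proves opposite, (S,S)-ProPhenol is used in step 6 and nothing else changes.

**Route**

Step 1
Reactants: 1 methyl isobutyrate; 2 5-iodopent-1-yne
Product: 4 methyl 2,2-dimethylhept-6-ynoate, via lithium enolate 3 (not isolated)
Conditions: LiN(iPr)2, THF, −78 °C; then 2, −78 °C to rt
Reagents that add atoms: none
Why: Enolate alkylation (SN2) of the lithium isobutyrate enolate with the primary iodide, which at −78 °C should be displaced faster than the acetylenic proton is transferred; the product has no α-hydrogen, so dialkylation cannot occur.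

Step 2
Reactants: 4 methyl 2,2-dimethylhept-6-ynoate
Product: 5 2,2-dimethylhept-6-yn-1-ol
Conditions: LiAlH4, Et2O, 0 °C
Reagents that add atoms: none
Why: Hydride reduction of the ester to the neopentyl primary alcohol; the isolated terminal alkyne is inert to LiAlH4.

Step 3
Reactants: 5 2,2-dimethylhept-6-yn-1-ol; 6 bromoethene (vinyl bromide)
Product: 8 (E)-2,2,6-trimethylnona-6,8-dien-1-ol, via alkenylalane 7 (not isolated)
Conditions: AlMe3 (3.5 equiv), Cp2ZrCl2 (25 mol %), CH2Cl2, 0 °C to rt; then 6 (1 M in THF), Pd(PPh3)4 (5 mol %), ZnCl2 (cat.), rt; aq. K2CO3 quench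
Reagents that add atoms: trimethylaluminium, C[Al](C)C
Why: Zirconium-catalysed syn-carboalumination of the terminal alkyne (Negishi methylalumination) puts CH3 on the internal and aluminium on the terminal carbon, the hydroxyl being masked in situ as its aluminium alkoxide, and palladium-catalysed cross-coupling of the alkenylalane with vinyl bromide proceeds with retention to give the E trisubstituted 1,3-diene.

Step 4
Reactants: 8 (E)-2,2,6-trimethylnona-6,8-dien-1-ol
Product: 9 (E)-2,2,6-trimethylnona-6,8-dienal
Conditions: Dess–Martin periodinane, CH2Cl2, 0 °C to rt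
Reagents that add atoms: none
Why: Dess–Martin oxidation of the neopentyl alcohol stops at the aldehyde and leaves the diene untouched; the aldehyde cannot enolise because its α-carbon is quaternary.

Step 5
Reactants: 10 propiolic acid; 11 2-(trimethylsilyl)ethanol
Product: 12 2-(trimethylsilyl)ethyl propiolate
Conditions: DCC, DMAP (5 mol %), CH2Cl2, −20 to 0 °C
Reagents that add atoms: none
Why: Steglich esterification (carbodiimide activation with DMAP acyl transfer), run cold to limit conjugate addition to the propiolate; the ester is chosen because fluoride removes it at the end without touching the benzoate or the oxirane.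

Step 6
Reactants: 9 (E)-2,2,6-trimethylnona-6,8-dienal; 12 2-(trimethylsilyl)ethyl propiolate
Product: 14 2-(trimethylsilyl)ethyl (4S,9E)-4-hydroxy-5,5,9-trimethyldodeca-9,11-dien-2-ynoate, via methylzinc alkynylide 13 (not isolated)
Conditions: (R,R)-ProPhenol (20 mol %), Me2Zn (3 equiv), Ph3PO (40 mol %), 12 (3 equiv), toluene, 4 °C
Reagents that add atoms: none
Why: Zinc–ProPhenol catalysed asymmetric alkynylation, in which the dinuclear complex formed from Me2Zn and the ligand holds the non-enolisable aldehyde and the zinc alkynylide in one chiral pocket and delivers the alkynyl group to the Re face, setting the carbinol centre (target C6; S in 14 because the alkynyl group outranks the quaternary carbon) by ligand control.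

Step 7
Reactants: 14 2-(trimethylsilyl)ethyl (4S,9E)-4-hydroxy-5,5,9-trimethyldodeca-9,11-dien-2-ynoate
Product: 16 2-(trimethylsilyl)ethyl (2Z,4R,9E)-4-hydroxy-2-iodo-5,5,9-trimethyldodeca-2,9,11-trienoate, via cyclic alkenylalanate 15 (not isolated)
Conditions: NaAlH2(OCH2CH2OMe)2 (Red-Al, 2 equiv), THF, −72 °C; then I2, THF, −72 to −20 °C
Reagents that add atoms: iodine, II
Why: Alkoxide-directed anti-hydroalumination of the 4-hydroxy-2-ynoate delivers hydride to C3 and aluminium to C2 within a five-membered oxa-alanate, so Al lies cis to C4, and iodinolysis of the C–Al bond with retention gives the (Z)-2-iodo enoate with the ester trans to C4 (the descriptor at C4 changes to R only because the CIP ranking changes); ester and diene are inert at −72 °C.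

Step 8
Reactants: 16 2-(trimethylsilyl)ethyl (2Z,4R,9E)-4-hydroxy-2-iodo-5,5,9-trimethyldodeca-2,9,11-trienoate
Product: 17 2-(trimethylsilyl)ethyl (2Z,4R,9E)-4-(benzoyloxy)-2-iodo-5,5,9-trimethyldodeca-2,9,11-trienoate
Conditions: BzCl, pyridine, DMAP (cat.), CH2Cl2, 0 °C to rt
Reagents that add atoms: benzoyl chloride, O=C(Cl)c1ccccc1
Why: DMAP-catalysed acylation of the hindered secondary allylic alcohol; no stereocentre or alkene is touched.

Step 9
Reactants: 17 2-(trimethylsilyl)ethyl (2Z,4R,9E)-4-(benzoyloxy)-2-iodo-5,5,9-trimethyldodeca-2,9,11-trienoate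
Product: 18 2-(trimethylsilyl)ethyl (2Z,4R)-4-(benzoyloxy)-8-[(2S,3S)-3-ethenyl-2-methyloxiran-2-yl]-2-iodo-5,5-dimethyloct-2-enoate
Conditions: ent-Shi ketone (L-fructose-derived, 30 mol %), KHSO5 (Oxone), K2CO3, Bu4NHSO4 (cat.), MeCN–CH2(OMe)2, aq. Na2B4O7/Na2EDTA buffer, 0 °C
Reagents that add atoms: potassium peroxymonosulfate (Oxone), [K+].[O-]S(=O)(=O)OO
Why: Shi asymmetric epoxidation, in which the chiral dioxirane transfers oxygen through a spiro transition state only to the electron-rich trisubstituted E alkene of the diene (the terminal vinyl group is a poor substrate and the iodo enoate is electron-poor), setting both oxirane carbons (S,S) at once, syn-stereospecifically and under reagent control independent of the remote benzoate centre.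

Step 10
Reactants: 18 2-(trimethylsilyl)ethyl (2Z,4R)-4-(benzoyloxy)-8-[(2S,3S)-3-ethenyl-2-methyloxiran-2-yl]-2-iodo-5,5-dimethyloct-2-enoate
Product: 20 2-(trimethylsilyl)ethyl (1S,4E,6R,11S)-6-(benzoyloxy)-7,7,11-trimethyl-12-oxabicyclo[9.1.0]dodec-4-ene-4-carboxylate, via B-alkyl-9-BBN borane 19 (not isolated)
Conditions: 9-BBN (2 equiv), THF, 0 °C to rt; then syringe-pump addition to PdCl2(dppf) (20 mol %), AsPh3 (20 mol %), Cs2CO3 (3 equiv), DMF–THF–H2O, 45 °C, 2 mM final concentration
Reagents that add atoms: none
Why: 9-BBN adds across the only unhindered alkene (the vinyl group on the oxirane) with boron at the terminal carbon, leaving the iodo enoate, both esters and the oxirane untouched; zerovalent palladium then inserts into the C–I bond with retention, the base-activated borate transfers its primary alkyl group to palladium, and reductive elimination forms target bond C3–C4. The closest known reaction type is the intramolecular B-alkyl Suzuki–Miyaura macrocyclisation used to close carbocycles of 12 or more members, here run on an alkylborane made in the flask from a vinyl oxirane. The 11-membered ring closes by C(sp3)–C(sp2) reductive elimination from a 12-membered alkyl(alkenyl)palladacycle, with C4=C5 staying endocyclic and ring carbons C3 and C6 cis. No stereocentre is created: C1, C11 and C6 pass through unchanged, and the alkene geometry is kept because oxidative addition and reductive elimination at sp2 carbon are stereoretentive. The selectivity needed is ring closure over oligomerisation, β-hydride elimination and protodeboronation; it is secured by the Z geometry of 18 (C–Pd bond on the same side as the tether), pseudo-high dilution, the wide-bite-angle dppf ligand with AsPh3 to speed reductive elimination, and the gem-dimethyl group, oxirane and alkene that restrict the chain.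

Step 11
Reactants: 20 2-(trimethylsilyl)ethyl (1S,4E,6R,11S)-6-(benzoyloxy)-7,7,11-trimethyl-12-oxabicyclo[9.1.0]dodec-4-ene-4-carboxylate
Product: 21 (1S,4E,6R,11S)-6-(benzoyloxy)-7,7,11-trimethyl-12-oxabicyclo[9.1.0]dodec-4-ene-4-carboxylic acid
Conditions: Bu4NF (3 equiv), THF, 0 °C to rt; aq. NaH2PO4 work-up (pH 4–5)
Reagents that add atoms: none
Why: Fluoride-induced fragmentation of the 2-(trimethylsilyl)ethyl ester (attack at silicon, loss of ethene and Me3SiF) frees the carboxylate while benzoate, oxirane and enoate geometry are left alone, and buffered acidification gives the acid without opening the oxirane.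

**Compound list**

1 | methyl isobutyrate | CC(C)C(=O)OC | starting material
2 | 5-iodopent-1-yne | ICCCC#C | starting material
3 | lithium enolate of 1, lithium 1-methoxy-2-methylprop-1-en-1-olate (not isolated) | [Li+].[O-]C(OC)=C(C)C | intermediate
4 | methyl 2,2-dimethylhept-6-ynoate | COC(=O)C(C)(C)CCCC#C | intermediate
5 | 2,2-dimethylhept-6-yn-1-ol | OCC(C)(C)CCCC#C | intermediate
6 | bromoethene (vinyl bromide) | BrC=C | starting material
7 | dimethylaluminium (E)-7-(dimethylalumanyl)-2,2,6-trimethylhept-6-en-1-olate (alkenylalane, not isolated) | C[Al](C)OCC(C)(C)CCC/C(C)=C/[Al](C)C | intermediate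
8 | (E)-2,2,6-trimethylnona-6,8-dien-1-ol | OCC(C)(C)CCC/C(C)=C/C=C | intermediate
9 | (E)-2,2,6-trimethylnona-6,8-dienal | O=CC(C)(C)CCC/C(C)=C/C=C | intermediate
10 | propiolic acid | OC(=O)C#C | starting material
11 | 2-(trimethylsilyl)ethanol | OCC[Si](C)(C)C | starting material
12 | 2-(trimethylsilyl)ethyl propiolate | C#CC(=O)OCC[Si](C)(C)C | intermediate
13 | methylzinc alkynylide of 12 (not isolated) | C[Zn]C#CC(=O)OCC[Si](C)(C)C | intermediate
14 | 2-(trimethylsilyl)ethyl (4S,9E)-4-hydroxy-5,5,9-trimethyldodeca-9,11-dien-2-ynoate | C[Si](C)(C)CCOC(=O)C#C[C@@H](O)C(C)(C)CCC/C(C)=C/C=C | intermediate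
15 | sodium cyclic alkenylalanate from anti-hydroalumination of 14: five-membered O–Al–C2=C3–C4 ring, two 2-methoxyethoxy groups on Al (not isolated) | [Na+].COCCO[Al-]1(OCCOC)O[C@@H](C(C)(C)CCC/C(C)=C/C=C)C=C1C(=O)OCC[Si](C)(C)C | intermediate
16 | 2-(trimethylsilyl)ethyl (2Z,4R,9E)-4-hydroxy-2-iodo-5,5,9-trimethyldodeca-2,9,11-trienoate | C[Si](C)(C)CCOC(=O)/C(I)=C/[C@@H](O)C(C)(C)CCC/C(C)=C/C=C | intermediate
17 | 2-(trimethylsilyl)ethyl (2Z,4R,9E)-4-(benzoyloxy)-2-iodo-5,5,9-trimethyldodeca-2,9,11-trienoate | C[Si](C)(C)CCOC(=O)/C(I)=C/[C@@H](OC(=O)c1ccccc1)C(C)(C)CCC/C(C)=C/C=C | intermediate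
18 | 2-(trimethylsilyl)ethyl (2Z,4R)-4-(benzoyloxy)-8-[(2S,3S)-3-ethenyl-2-methyloxiran-2-yl]-2-iodo-5,5-dimethyloct-2-enoate | C[Si](C)(C)CCOC(=O)/C(I)=C/[C@@H](OC(=O)c1ccccc1)C(C)(C)CCC[C@]1(C)O[C@H]1C=C | intermediate
19 | 2-(trimethylsilyl)ethyl (2Z,4R)-4-(benzoyloxy)-8-{(2S,3S)-3-[2-(9-borabicyclo[3.3.1]nonan-9-yl)ethyl]-2-methyloxiran-2-yl}-2-iodo-5,5-dimethyloct-2-enoate (not isolated) | C[Si](C)(C)CCOC(=O)/C(I)=C/[C@@H](OC(=O)c1ccccc1)C(C)(C)CCC[C@]1(C)O[C@H]1CCB1C2CCCC1CCC2 | intermediate
20 | 2-(trimethylsilyl)ethyl (1S,4E,6R,11S)-6-(benzoyloxy)-7,7,11-trimethyl-12-oxabicyclo[9.1.0]dodec-4-ene-4-carboxylate | CC1(C)CCC[C@]2(C)O[C@H]2CC/C(C(=O)OCC[Si](C)(C)C)=C\[C@H]1OC(=O)c1ccccc1 | intermediate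
21 | (1S,4E,6R,11S)-6-(benzoyloxy)-7,7,11-trimethyl-12-oxabicyclo[9.1.0]dodec-4-ene-4-carboxylic acid | CC1(C)CCC[C@]2(C)O[C@H]2CC/C(C(=O)O)=C\[C@H]1OC(=O)c1ccccc1 | target

**Count**

Total steps: 11. Longest linear sequence: 10 (steps 1–4 and 6–11); step 5 is a one-step branch.

**Steps most likely to fail**

Step 10. Ring closure may lose out to oligomerisation, protodeboronation or β-hydride elimination, or the oxirane beside the borane may open during hydroboration or coupling. The fallback closes the carbocycle before the oxirane is made. It sets out from 17: 9-BBN adds to the terminal alkene of the diene to give the homoallylic borane 2-(trimethylsilyl)ethyl (2Z,4R,9E)-4-(benzoyloxy)-12-(9-borabicyclo[3.3.1]nonan-9-yl)-2-iodo-5,5,9-trimethyldodeca-2,9-dienoate F1 (not isolated). Under the same PdCl2(dppf)/AsPh3/Cs2CO3 high-dilution conditions this should cyclise to 2-(trimethylsilyl)ethyl (1E,3R,8E)-3-(benzoyloxy)-4,4,8-trimethylcycloundeca-1,8-diene-1-carboxylate F2. Epoxidation of its only electron-rich alkene with the ent-Shi ketone and KHSO5 is then expected to give 20, where the route is rejoined.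

Step 9. The dioxirane may oxidise the C–I bond, or the acid-sensitive vinyl oxirane may be lost on isolation at this late stage. The fallback epoxidises before iodine is introduced. It sets out from 14: the same ent-Shi epoxidation of the diene (the ynoate is inert to the dioxirane) should give 2-(trimethylsilyl)ethyl (4S)-8-[(2S,3S)-3-ethenyl-2-methyloxiran-2-yl]-4-hydroxy-5,5-dimethyloct-2-ynoate F3. NaAlH2(OCH2CH2OMe)2 at −72 °C followed by N-iodosuccinimide (to avoid Lewis-acidic aluminium iodides near the oxirane) should give 2-(trimethylsilyl)ethyl (2Z,4R)-8-[(2S,3S)-3-ethenyl-2-methyloxiran-2-yl]-4-hydroxy-2-iodo-5,5-dimethyloct-2-enoate F4. Benzoylation as in step 8 returns to 18.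

Step 6. Addition to the α-quaternary aldehyde may be slow or show poor facial selectivity. The fallback sets the carbinol centre by reduction instead of addition. It sets out from 9 and 12: the lithium alkynylide of 12 (LiN(SiMe3)2, THF, −78 °C) adds to 9 to give 2-(trimethylsilyl)ethyl (9E)-4-hydroxy-5,5,9-trimethyldodeca-9,11-dien-2-ynoate, racemic at C4, F5. Dess–Martin oxidation gives the ynone 2-(trimethylsilyl)ethyl (9E)-5,5,9-trimethyl-4-oxododeca-9,11-dien-2-ynoate F6. Corey–Bakshi–Shibata reduction with catecholborane and (S)-2-methyl-CBS-oxazaborolidine (tert-alkyl as the large group, alkynyl as the small one) should give 14.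

Further compounds
F1 | step 10 | 2-(trimethylsilyl)ethyl (2Z,4R,9E)-4-(benzoyloxy)-12-(9-borabicyclo[3.3.1]nonan-9-yl)-2-iodo-5,5,9-trimethyldodeca-2,9-dienoate (not isolated) | C[Si](C)(C)CCOC(=O)/C(I)=C/[C@@H](OC(=O)c1ccccc1)C(C)(C)CCC/C(C)=C/CCB1C2CCCC1CCC2
F2 | step 10 | 2-(trimethylsilyl)ethyl (1E,3R,8E)-3-(benzoyloxy)-4,4,8-trimethylcycloundeca-1,8-diene-1-carboxylate | CC1(C)CCC/C(C)=C/CC/C(C(=O)OCC[Si](C)(C)C)=C\[C@H]1OC(=O)c1ccccc1
F3 | step 9 | 2-(trimethylsilyl)ethyl (4S)-8-[(2S,3S)-3-ethenyl-2-methyloxiran-2-yl]-4-hydroxy-5,5-dimethyloct-2-ynoate | C[Si](C)(C)CCOC(=O)C#C[C@@H](O)C(C)(C)CCC[C@]1(C)O[C@H]1C=C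
F4 | step 9 | 2-(trimethylsilyl)ethyl (2Z,4R)-8-[(2S,3S)-3-ethenyl-2-methyloxiran-2-yl]-4-hydroxy-2-iodo-5,5-dimethyloct-2-enoate | C[Si](C)(C)CCOC(=O)/C(I)=C/[C@@H](O)C(C)(C)CCC[C@]1(C)O[C@H]1C=C
F5 | step 6 | 2-(trimethylsilyl)ethyl (9E)-4-hydroxy-5,5,9-trimethyldodeca-9,11-dien-2-ynoate, racemic at C4 | C[Si](C)(C)CCOC(=O)C#CC(O)C(C)(C)CCC/C(C)=C/C=C
F6 | step 6 | 2-(trimethylsilyl)ethyl (9E)-5,5,9-trimethyl-4-oxododeca-9,11-dien-2-ynoate | C[Si](C)(C)CCOC(=O)C#CC(=O)C(C)(C)CCC/C(C)=C/C=C
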